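Read at its first sample, the south-east run already holds 35% single product at 0.667 h against 38% at 8.00 h, and the east run holds 102% triple product at 1.33 h against 97% at 8.00 h, with a scatter of 2 percentage points on a reading.

in all of them: starting material 0.056 M

| run | reagent | remark | time |
|---|---|---|---|
| north-east | 0.026 M | run made earlier |  |
| south-east | 0.064 M | run made earlier |  |
| east | 0.20 M | run made earlier |  |
| ash | 0.0280 M |  | 10 h |
| cedar | 0.168 M |  | 10 h |

- north-east (time / h: triple product / %, single product / %): 1.33: 2, 31; 3.00: 3, 26; 4.00: 2, 32; 6.00: 0, 27; 8.00: 0, 30
- south-east (time / h: triple product / %, single product / %): 0.667: 11, 35; 2.00: 7, 36; 3.00: 13, 35; 5.00: 9, 37; 8.00: 4, 38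
- east (time / h: triple product / %, single product / %): 1.33: 102, 0; 3.00: 96, 0; 4.00: 94, 0; 6.00: 97, 0; 8.00: 97, 2

(readings scatter by 2 percentage points)

- steps that have been proposed: reagent + single product -> over-reaction product; reagent + single product -> double product; reagent + double product -> triple product; starting material + reagent -> single product

1. which of these holds the largest part of the starting material at the end of ash (double product / single product / starting material / triple product)
2. which of these holds the largest part of the starting material at the end of cedar (double product / single product / starting material / triple product)
3. how much triple product is there at the end of cedar, in percent of the starting material charged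

On the first rung of the ladder of times stand the additions, whose products already stand at the first samples. On the next rung, up to 8.00 h, the two series quoted move by 3 points and 5 points, and the asked time is longer still, at 10 h. The mixture is therefore reckoned from a budget, not a clock. The reagent budget b is the reagent charged per starting material charged, 3.00 in cedar and 0.500 in ash. Reagent is the limiting reagent in ash. Every starting material consumed has taken at least one reagent, so at least 50.0% of it remains in ash. The north-east run, with b of 0.464, reads single product near 30%, so starting material should lead in ash. Triple product costs 3 reagents per starting material, which is cedar's whole budget. East keeps a larger surplus over that cost, so cedar's last step slows as reagent and double product fall together. Its triple product is reckoned here near east's mean reading, 97.2%, on the assumption that this tail ends within 10 h.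

The forecast, holding that “each run is simply limited by reagent”, names starting material for ash, triple product for cedar and 94% triple product. The simulation gives starting material at 60.5% in ash, and triple product at 96.8% in cedar.

    reagent + single product → over-reaction product (k = 0.00714 M⁻¹ s⁻¹)
    reagent + single product → double product (k = 0.213 M⁻¹ s⁻¹)
    reagent + double product → triple product (k = 0.194 M⁻¹ s⁻¹)
    starting material + reagent → single product (k = 0.218 M⁻¹ s⁻¹)

Cedar's budget of 3.00 closes: triple product at 3 reagents and over-reaction product at 2 spend 2.97, and the 1.08% of reagent left brings this to 3.00. The neighbour with 0.042 M reagent has b of 0.750, spends 0.750 and keeps 46.6% starting material. In cedar, double product falls from 0.00974% at 5.00 h to 0% at 10.0 h. Ten times the time leaves cedar's triple product unchanged: at 100 h it stands at 96.8%.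

The readings come from a simulation with made-up constants, noise included.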